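**Retrosynthetic overview**
1. Target ⇒ ternaphthalene-hexaol: the three methyl groups go on last, onto the three unhindered peri (C8-type) hydroxyls.
2. Hexaol ⇒ ternaphthalene-1,1',1''-triol: the three C8–O bonds are made late, in one flask, by silicon-tethered peri C–H oxygenation directed by each C1 oxygen (key step).
3. Triol ⇒ 2,4-dibromonaphthalen-1-ol plus two (1-methoxynaphthalen-2-yl)boronic acid units by double Suzuki coupling, then O-demethylation.
4. Boronic acid ⇒ 1-methoxynaphthalene by C2 lithiation and borylation.
5. No carbocycle is built: all three naphthalene ring systems are bought intact. The only rings formed are three transient oxasilole rings in the key step, after both biaryl bonds are in place.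

Assumption: the SMILES has no stereodescriptor and the molecule has no stereocentre. Both biaryl axes carry too few ortho substituents to be configurationally stable at room temperature, so the target is one stereochemically undefined compound and no step needs stereocontrol.

Both starting materials (1 and 5) are inexpensive catalogue compounds.

Step 1
Reactants: 1 1-methoxynaphthalene
Product: 4 (1-methoxynaphthalen-2-yl)boronic acid, via (1-methoxynaphthalen-2-yl)lithium 2 (not isolated), via lithium aryl(triisopropoxy)borate 3 (not isolated)
Conditions: n-BuLi (1.1 equiv), TMEDA (1.1 equiv), hexane, rt, 2 h; B(OiPr)3 (1.5 equiv), THF, −78 °C → rt; 1 M HCl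
Reagents that add atoms: triisopropyl borate, CC(C)OB(OC(C)C)OC(C)C; water, O
Why: Directed ortho-metalation, in which n-BuLi/TMEDA removes the C2 proton next to the methoxy group under kinetic control (peri C8 lithiation needs t-BuLi and equilibration), followed by borylation of the aryllithium 2 to the ate complex 3, which aqueous acid hydrolyses to 4.

Step 2
Reactants: 5 2,4-dibromonaphthalen-1-ol; 4 (1-methoxynaphthalen-2-yl)boronic acid (2.5 equiv)
Product: 6 2,4-bis(1-methoxynaphthalen-2-yl)naphthalen-1-ol
Conditions: Pd(OAc)2 (5 mol%), SPhos (10 mol%), K3PO4 (5 equiv), toluene/H2O 5:1, degassed, 90 °C, 16 h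
Reagents that add atoms: none
Why: Double Suzuki–Miyaura coupling, in which SPhos-ligated zerovalent palladium formed from Pd(OAc)2 inserts into both C–Br bonds of the naphtholate of 5 and couples each with the ortho-methoxy boronic acid 4 (excess covers protodeboronation), free phenols being tolerated under phosphate base.

Step 3
Reactants: 6 2,4-bis(1-methoxynaphthalen-2-yl)naphthalen-1-ol
Product: 8 [2,2':4',2''-ternaphthalene]-1,1',1''-triol, via tris(dibromoboryl) ether 7 (not isolated)
Conditions: BBr3 (4 equiv), CH2Cl2, −78 → 0 °C, 3 h; then H2O, 0 °C; handle under Ar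
Reagents that add atoms: none
Why: Lewis-acid ether cleavage, in which BBr3 complexes each methoxy oxygen and bromide removes the methyl group by SN2 (the free naphthol is borylated too), and water hydrolyses the aryl borate 7 to 8 at a temperature too low for cyclodehydration of the 2,2'-diol to a dinaphthofuran.

Step 4
Reactants: 8 [2,2':4',2''-ternaphthalene]-1,1',1''-triol
Product: 11 [2,2':4',2''-ternaphthalene]-1,1',1'',8,8',8''-hexaol, via tris(diethylsilyl) ether 9 (not isolated), via tris(oxasilole) 10 (not isolated)
Conditions: Et2SiHCl (3.6 equiv), Et3N (4 equiv), THF, 0 °C → rt, filter under Ar; [Ir(cod)OMe]2 (4 mol%), 3,4,7,8-tetramethyl-1,10-phenanthroline (9 mol%), norbornene (4 equiv), THF, 100 °C, 16 h; then 30% aq H2O2 (4.5 equiv), KHCO3, THF/MeOH 1:1, 0 °C → rt, under Ar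
Reagents that add atoms: hydrogen peroxide, OO
Why: Proposed new method: threefold silicon-tethered peri C–H oxygenation of 1-naphthols. Each ArO–SiEt2H group adds its Si–H bond to the phenanthroline-ligated iridium silyl catalyst, and the O–Si tether holds the metal over the coplanar peri C8–H bond about 2.5 Å away (C2 is blocked by an aryl group in all three units, so no ortho site exists). C–H cleavage and C–Si reductive elimination then close a five-membered naphtho[1,8-cd][1,2]oxasilole, a ring isosteric with the stable 1,8-naphthosultone, while norbornene takes up the H2. This five-ring closure should outrun the six-ring closure onto the twisted neighbouring naphthalene, whose nearest C–H is either flanked by two aryl groups or out of plane. Hydroperoxide finally adds to the strained silicon and the aryl group migrates from Si to O (Tamao–Fleming oxidation), which makes each C8–O bond. The closest known reaction type is the hydrosilyl-ether-tethered, hydroxyl-directed iridium-catalysed ortho C–H silylation of benzylic alcohols followed by Tamao–Fleming oxidation; it passes through a metallacycle of the same size but is not established for the peri C–H bond of a 2-aryl-1-naphthol, nor three times in one substrate.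

Step 5
Reactants: 11 [2,2':4',2''-ternaphthalene]-1,1',1'',8,8',8''-hexaol
Product: 12 8,8',8''-trimethoxy-[2,2':4',2''-ternaphthalene]-1,1',1''-triol
Conditions: MeI (3.3 equiv), K2CO3 (3.3 equiv), acetone, rt, Ar, dark (crude 11 used at once)
Reagents that add atoms: iodomethane, CI
Why: Regioselective Williamson ether synthesis, in which K2CO3 forms only the hydrogen-bonded monoanion of each peri-diol, iodomethane alkylates it at the open C8 oxygen and not at the C1 oxygen flanked by the C2 aryl group, and the remaining C1–OH, locked in an O–H···OMe hydrogen bond, is not deprotonated further, so methylation stops at three.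

**Compound list**
1 | 1-methoxynaphthalene | COc1cccc2ccccc12 | starting material
2 | (1-methoxynaphthalen-2-yl)lithium | COc1c([Li])ccc2ccccc12 | intermediate
3 | lithium (1-methoxynaphthalen-2-yl)tri(propan-2-yloxy)borate | [Li+].COc1c([B-](OC(C)C)(OC(C)C)OC(C)C)ccc2ccccc12 | intermediate
4 | (1-methoxynaphthalen-2-yl)boronic acid | COc1c(B(O)O)ccc2ccccc12 | intermediate
5 | 2,4-dibromonaphthalen-1-ol | Oc1c(Br)cc(Br)c2ccccc12 | starting material
6 | 2,4-bis(1-methoxynaphthalen-2-yl)naphthalen-1-ol | Oc1c(-c2ccc3ccccc3c2OC)cc(-c2ccc3ccccc3c2OC)c2ccccc12 | intermediate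
7 | 1,1',1''-tris[(dibromoboranyl)oxy]-2,2':4',2''-ternaphthalene | BrB(Br)Oc1c(-c2ccc3ccccc3c2OB(Br)Br)cc(-c2ccc3ccccc3c2OB(Br)Br)c2ccccc12 | intermediate
8 | [2,2':4',2''-ternaphthalene]-1,1',1''-triol | Oc1c(-c2ccc3ccccc3c2O)cc(-c2ccc3ccccc3c2O)c2ccccc12 | intermediate
9 | 1,1',1''-tris[(diethylsilyl)oxy]-2,2':4',2''-ternaphthalene | CC[SiH](CC)Oc1c(-c2ccc3ccccc3c2O[SiH](CC)CC)cc(-c2ccc3ccccc3c2O[SiH](CC)CC)c2ccccc12 | intermediate
10 | tris(oxasilole): the 2,2':4',2''-ternaphthalene of 8 in which each unit carries an O1–SiEt2–C8 bridge, i.e. three 2,2-diethyl-2H-naphtho[1,8-cd][1,2]oxasilole units | CC[Si]1(CC)Oc2c(-c4ccc5cccc6c5c4O[Si]6(CC)CC)cc(-c4ccc5cccc6c5c4O[Si]6(CC)CC)c3cccc1c23 | intermediate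
11 | [2,2':4',2''-ternaphthalene]-1,1',1'',8,8',8''-hexaol | Oc1cccc2ccc(-c3cc(-c4ccc5cccc(O)c5c4O)c4cccc(O)c4c3O)c(O)c12 | intermediate
12 | 8,8',8''-trimethoxy-[2,2':4',2''-ternaphthalene]-1,1',1''-triol (CNP0482979.0) | COc1cccc2ccc(-c3cc(-c4ccc5cccc(OC)c5c4O)c4cccc(OC)c4c3O)c(O)c12 | target

**Totals**
Total step count: 5. Longest linear sequence: 5 steps (1 → 4 → 6 → 8 → 11 → 12).

**Three steps most likely to fail**

Step 4 (the proposed new method). The risks are six-ring closure onto a neighbouring naphthalene instead of peri closure, incomplete threefold silylation, and over-oxidation of the electron-rich hexaol by H2O2. The fallback uses known chemistry and pre-oxygenated building blocks; it sets out from 1 and comes back to the route at 12. Compound 1 is lithiated at the peri position with t-BuLi (cyclohexane, rt, thermodynamic control), quenched with B(OMe)3 and oxidised with alkaline H2O2 to 8-methoxynaphthalen-1-ol F1. One portion of F1 is dibrominated with NBS (2 equiv, MeCN, 0 °C) to 2,4-dibromo-8-methoxynaphthalen-1-ol F2. The other portion is protected with MOMCl/iPr2NEt as 1-methoxy-8-(methoxymethoxy)naphthalene F3, which is lithiated next to the OMOM group with n-BuLi and borylated with B(OiPr)3 to [8-methoxy-1-(methoxymethoxy)naphthalen-2-yl]boronic acid F4. Double Suzuki coupling of F2 with F4 (Pd(OAc)2, SPhos, K3PO4, toluene/H2O, 90 °C) gives 2,4-bis[8-methoxy-1-(methoxymethoxy)naphthalen-2-yl]-8-methoxynaphthalen-1-ol F5, and HCl in MeOH removes both MOM groups to give 12.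

Step 5 (threefold regioselective methylation of an air-sensitive hexaol). The risks are methylation at a C1 oxygen, over-methylation, and oxidative loss of 11. The fallback replaces selective alkylation by exhaustive alkylation and selective dealkylation; it sets out from 11 and comes back at 12. Compound 11 is fully methylated (MeI, NaH, DMF, 0 °C → rt) to the air-stable 1,1',1'',8,8',8''-hexamethoxy-2,2':4',2''-ternaphthalene F6. BCl3 (3.3 equiv, CH2Cl2, −78 → −20 °C) then cleaves only the three C1-type methoxy groups. Each of these is the most crowded, out-of-plane ether, flanked by the C2 aryl group and the peri methoxy group, and Lewis acids are known to single out such flanked methoxy groups, as in 1,2,3-trimethoxyarenes. Aqueous work-up gives 12.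

Step 2 (double coupling on an unprotected, electron-rich dibromonaphthol with a hindered boronic acid). The risks are stalling at the mono-coupled bromide and protodeboronation of 4. The fallback changes both the nucleophile and the phenol masking; it sets out from 5 and 2 and comes back at 8. Compound 5 is methylated (MeI, K2CO3, acetone, reflux) to 2,4-dibromo-1-methoxynaphthalene F7. Aryllithium 2, made as in step 1, is transmetalated with ZnCl2 to chlorido(1-methoxynaphthalen-2-yl)zinc F8. Negishi coupling of F7 with F8 (2.5 equiv; Pd(OAc)2, SPhos, THF, 60 °C) gives 1-methoxy-2,4-bis(1-methoxynaphthalen-2-yl)naphthalene F9, and BBr3 under the conditions of step 3 cleaves all three methyl ethers to give 8.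

**Further compounds**
F1 | step 4 | 8-methoxynaphthalen-1-ol | COc1cccc2cccc(O)c12
F2 | step 4 | 2,4-dibromo-8-methoxynaphthalen-1-ol | COc1cccc2c(Br)cc(Br)c(O)c12
F3 | step 4 | 1-methoxy-8-(methoxymethoxy)naphthalene | COCOc1cccc2cccc(OC)c12
F4 | step 4 | [8-methoxy-1-(methoxymethoxy)naphthalen-2-yl]boronic acid | COCOc1c(B(O)O)ccc2cccc(OC)c12
F5 | step 4 | 2,4-bis[8-methoxy-1-(methoxymethoxy)naphthalen-2-yl]-8-methoxynaphthalen-1-ol | COc1cccc2ccc(-c3cc(-c4ccc5cccc(OC)c5c4OCOC)c4cccc(OC)c4c3O)c(OCOC)c12
F6 | step 5 | 1,1',1'',8,8',8''-hexamethoxy-2,2':4',2''-ternaphthalene | COc1cccc2ccc(-c3cc(-c4ccc5cccc(OC)c5c4OC)c4cccc(OC)c4c3OC)c(OC)c12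
F7 | step 2 | 2,4-dibromo-1-methoxynaphthalene | COc1c(Br)cc(Br)c2ccccc12
F8 | step 2 | chlorido(1-methoxynaphthalen-2-yl)zinc | COc1c([Zn]Cl)ccc2ccccc12
F9 | step 2 | 1-methoxy-2,4-bis(1-methoxynaphthalen-2-yl)naphthalene | COc1c(-c2ccc3ccccc3c2OC)cc(-c2ccc3ccccc3c2OC)c2ccccc12
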